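**Retrosynthetic overview**
- (2S)-6,8-Diprenylnaringenin ⇒ desilylation ⇒ ligand-controlled 1,4-hydride addition to the flat 6,8-diprenylflavone. Ring C is carried one oxidation level too high (C2 sp2), and C2, the only stereocentre, is set late.
- Flavone ⇒ one-operation [3+3] union of unprotected 2,4-diprenylphloroglucinol (ring A; O1 and C4a as O,C-bis-nucleophile) with ethyl 4-hydroxybenzoylacetate (C4–C3–C2 plus ring B; bis-electrophile through its aroylketene). C4–C4a and O1–C2 form together and ring C closes.
- Enabling feature: ring A is a hexasubstituted phloroglucinol with the same prenyl group on C6 and C8, so its precursor has a mirror plane through C7 and C4a. C4a is the only ring carbon bearing H and lies between two equivalent OH groups (future O1 and 5-OH). C-acylation therefore has one site, and closure by either OH gives the same ring C.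
- Ring order: rings A and B are bought (A is prenylated twice first); ring C is formed last, in the key step.

Key step: step 3

Assumption: (S)-DTBM-SEGPHOS is taken as the ligand antipode whose copper hydride attacks the C2 face that leads to 2S. If the sense is opposite, the (R)-ligand is used and nothing else changes.

Step 1
Reactants: 1 phloroglucinol; 2 prenyl bromide (1-bromo-3-methylbut-2-ene)
Product: 3 2,4-diprenylphloroglucinol
Conditions: 2 (2.0 equiv), KOH (2.0 equiv), H2O, 0 °C → rt, Ar; chromatography; used at once
Reagents that add atoms: none
Why: In water the phloroglucinolate behaves as a vinylogous enolate, so SN2 attack on the primary allylic bromide should go through carbon rather than oxygen (nuclear prenylation, C-alkylation of a phenolate), and two equivalents should make the 2,4-dialkylated triol the main component, which is separated from mono- and triprenylated material.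

Step 2
Reactants: 4 4'-hydroxyacetophenone; 5 diethyl carbonate
Product: 6 ethyl 3-(4-hydroxyphenyl)-3-oxopropanoate
Conditions: NaH (3.2 equiv), 5 (excess), THF, reflux; then aq HCl, 0 °C
Reagents that add atoms: none
Why: Crossed Claisen condensation, in which the ketone enolate (the phenol is parked as its phenoxide) is ethoxycarbonylated by the non-enolisable carbonate and the equilibrium is pulled by deprotonation of the β-keto ester.

Step 3
Reactants: 3 2,4-diprenylphloroglucinol; 6 ethyl 3-(4-hydroxyphenyl)-3-oxopropanoate
Product: 10 6,8-diprenylapigenin, via 4-hydroxybenzoylketene 7 (not isolated), via chelated 1,3-diketone 8 (not isolated), via 2-hydroxyflavanone hemiketal 9 (not isolated)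
Conditions: 6 (1.5 equiv), neat melt, 230–240 °C (microwave or metal bath), Ar, 10–20 min, EtOH/H2O vented
Reagents that add atoms: none
Why: Above about 200 °C the β-keto ester 6 loses ethanol to give the aroylketene 7, which adds reversibly to the OH groups of 3 but is drained irreversibly by C-acylation of the one free ring carbon (future C4a), giving the chelated diketone 8 (C4–C4a bond). One of the two OH groups flanking the new acyl group then adds to the aryl ketone carbon (future C2) in a 6-exo-trig closure to hemiketal 9 (O1–C2 bond), and loss of water gives the aromatic 4-pyrone, ring C. The closest known reaction type is the Mentzer pyrone synthesis, the thermal or microwave condensation of phloroglucinols with aroylacetates to 5,7-dihydroxyflavones. No stereocentre is formed: C2 is left sp2 on purpose and is set in step 5. Site selectivity is secured by the substrate, since C4a is the only CH of ring A and the two flanking OH groups are related by the mirror plane, so only one flavone can result. Chemoselectivity rests on the neutral, reagent-free melt: without acid the Pechmann mode (4-arylcoumarin) and the cyclisation of the ortho-prenylphenol units to chromans should stay behind, and such units are known to survive the temperatures of aromatic Claisen rearrangements.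

Step 4
Reactants: 10 6,8-diprenylapigenin
Product: 11 5,7,4'-tris-O-TBS-6,8-diprenylapigenin
Conditions: TBSOTf (4 equiv), 2,6-lutidine (6 equiv), CH2Cl2, 0 °C → rt
Reagents that add atoms: tert-butyldimethylsilyl triflate (TBSOTf), CC(C)(C)[Si](C)(C)OS(=O)(=O)C(F)(F)F
Why: The silyl triflate is electrophilic enough to silylate also the chelated 5-OH and the 7-OH between the two prenyl groups (O-silylation of phenols), which removes every acidic proton and the 5-OH/C4=O chelate before the hydride step, while the buffered medium leaves the prenyl groups untouched.

Step 5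
Reactants: 11 5,7,4'-tris-O-TBS-6,8-diprenylapigenin
Product: 12 (2S)-5,7,4'-tris-O-TBS-6,8-diprenylnaringenin
Conditions: Cu(OAc)2·H2O (5 mol %), (S)-DTBM-SEGPHOS (5.5 mol %), (EtO)2MeSiH (3 equiv), t-BuOH (2 equiv), toluene, 0 °C → rt
Reagents that add atoms: none
Why: Ligand-controlled asymmetric conjugate reduction with copper hydride, a reaction type known for 2-substituted chromones: the chiral L*CuH should add hydride to one face of C2 of the planar pyrone (setting 2S), t-BuOH protonates the copper enolate at C3 while the silane regenerates the hydride, and the isolated prenyl alkenes, the aryl silyl ethers and the hindered, electron-rich C4 ketone should not react.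

Step 6
Reactants: 12 (2S)-5,7,4'-tris-O-TBS-6,8-diprenylnaringenin
Product: 13 (2S)-6,8-diprenylnaringenin
Conditions: Et3N·3HF (excess), THF, 0 °C → rt
Reagents that add atoms: none
Why: Fluoride-driven Si–O cleavage in a slightly acidic medium frees the three phenols without phenoxide formation, so retro-oxa-Michael opening of ring C (the racemisation path of C2) and acid cyclisation of the prenyl groups onto the neighbouring OH groups should both be avoided.

**Compound list**
1 | phloroglucinol (benzene-1,3,5-triol) | Oc1cc(O)cc(O)c1 | starting material
2 | prenyl bromide (1-bromo-3-methylbut-2-ene) | CC(C)=CCBr | starting material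
3 | 2,4-diprenylphloroglucinol [2,4-bis(3-methylbut-2-enyl)benzene-1,3,5-triol] | CC(C)=CCc1c(O)cc(O)c(CC=C(C)C)c1O | intermediate
4 | 4'-hydroxyacetophenone | CC(=O)c1ccc(O)cc1 | starting material
5 | diethyl carbonate | CCOC(=O)OCC | starting material
6 | ethyl 3-(4-hydroxyphenyl)-3-oxopropanoate | CCOC(=O)CC(=O)c1ccc(O)cc1 | intermediate
7 | 4-hydroxybenzoylketene (not isolated) | O=C=CC(=O)c1ccc(O)cc1 | intermediate
8 | 1-[2,4,6-trihydroxy-3,5-bis(3-methylbut-2-enyl)phenyl]-3-(4-hydroxyphenyl)propane-1,3-dione (not isolated) | CC(C)=CCc1c(O)c(CC=C(C)C)c(O)c(c1O)C(=O)CC(=O)c1ccc(O)cc1 | intermediate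
9 | 2,5,7-trihydroxy-2-(4-hydroxyphenyl)-6,8-diprenylchroman-4-one, racemic hemiketal (not isolated) | CC(C)=CCc1c(O)c(CC=C(C)C)c2c(c1O)C(=O)CC(O)(c1ccc(O)cc1)O2 | intermediate
10 | 6,8-diprenylapigenin [5,7-dihydroxy-2-(4-hydroxyphenyl)-6,8-bis(3-methylbut-2-enyl)-4H-chromen-4-one] | CC(C)=CCc1c(O)c(CC=C(C)C)c2c(c1O)C(=O)C=C(c1ccc(O)cc1)O2 | intermediate
11 | 5,7,4'-tris-O-TBS-6,8-diprenylapigenin | CC(C)=CCc1c(O[Si](C)(C)C(C)(C)C)c(CC=C(C)C)c2c(c1O[Si](C)(C)C(C)(C)C)C(=O)C=C(c1ccc(O[Si](C)(C)C(C)(C)C)cc1)O2 | intermediate
12 | (2S)-5,7,4'-tris-O-TBS-6,8-diprenylnaringenin | CC(C)=CCc1c(O[Si](C)(C)C(C)(C)C)c(CC=C(C)C)c2c(c1O[Si](C)(C)C(C)(C)C)C(=O)C[C@@H](c1ccc(O[Si](C)(C)C(C)(C)C)cc1)O2 | intermediate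
13 | (2S)-6,8-diprenylnaringenin | CC(C)=CCc1c(O)c(CC=C(C)C)c2c(c1O)C(=O)C[C@@H](c1ccc(O)cc1)O2 | target

**Total step count:** 6. **Longest linear sequence:** 5 steps (1, 3, 4, 5, 6; the branch 2, 3, 4, 5, 6 is equally long).

**Steps most likely to fail**

Most at risk is step 3. In the hot melt the ortho-prenylphenol units may close to chromans, the electron-rich triol may oxidise, or the reaction may stall at the O-acyl stage. The fallback reverses the order of events and sets out from 1 and 6. The same melt annulation is run on 1 itself, the parent case of this reaction, to give apigenin F1. The two prenyl groups are then placed on C6 and C8 by nuclear prenylation of the 5,7-dihydroxyflavone with 2 (KOH, MeOH). The route is rejoined at 10.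

Second is step 5. Three things may go wrong:
- hydride transfer to the electron-rich, vinylogous-ester-like pyrone may be sluggish;
- facial selectivity may be poor;
- the copper enolate may expel the ring aryloxide and open ring C.

The fallback replaces asymmetric induction by resolution and sets out from 11. An achiral copper hydride (Cu(OAc)2·H2O, 1,2-bis(diphenylphosphino)benzene, same silane and alcohol) should give the racemic silyl-protected flavanone F2. Kinetic resolution by asymmetric transfer hydrogenation follows, using RhCl(Cp*)[(R,R)-TsDPEN] or its mirror image, whichever consumes the 2R ketone faster, with HCO2H/Et3N in EtOAc. This should reduce the 2R ketone to the 2,4-cis-flavan-4-ol F3. The untouched 2S ketone is separated by chromatography, and the route is rejoined at 12.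

Third is step 1. Alkylation of three equivalent ring carbons is statistical. Under- and over-prenylation, geminal dialkylation with loss of aromaticity, and O-alkylation may all erode the wanted triol. The fallback blocks the third carbon with a traceless group and sets out from 1. Kolbe–Schmitt carboxylation (KHCO3, H2O, 50–60 °C) gives 2,4,6-trihydroxybenzoic acid F4. C-prenylation of its salt with 2 (KOH, H2O, 0 °C) can then reach only the two remaining ring CH positions and gives 2,4,6-trihydroxy-3,5-diprenylbenzoic acid F5. Gentle heating (toluene, 110 °C) decarboxylates this phloroglucinolcarboxylic acid, and the route is rejoined at 3.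

**Further compounds**
F1 | step 3 | apigenin [5,7-dihydroxy-2-(4-hydroxyphenyl)-4H-chromen-4-one] | O=C1C=C(c2ccc(O)cc2)Oc2cc(O)cc(O)c12
F2 | step 5 | racemic 5,7,4'-tris-O-TBS-6,8-diprenylnaringenin | CC(C)=CCc1c(O[Si](C)(C)C(C)(C)C)c(CC=C(C)C)c2c(c1O[Si](C)(C)C(C)(C)C)C(=O)CC(c1ccc(O[Si](C)(C)C(C)(C)C)cc1)O2
F3 | step 5 | (2R,4R)-5,7,4'-tris-O-TBS-6,8-diprenylflavan-4-ol (2,4-cis) | CC(C)=CCc1c(O[Si](C)(C)C(C)(C)C)c(CC=C(C)C)c2c(c1O[Si](C)(C)C(C)(C)C)[C@H](O)C[C@H](c1ccc(O[Si](C)(C)C(C)(C)C)cc1)O2
F4 | step 1 | 2,4,6-trihydroxybenzoic acid | O=C(O)c1c(O)cc(O)cc1O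
F5 | step 1 | 2,4,6-trihydroxy-3,5-diprenylbenzoic acid | CC(C)=CCc1c(O)c(CC=C(C)C)c(O)c(C(=O)O)c1O
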